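Slow exchange lets you audit these flasks while they run.

| flask | starting complex | incoming ligand | leaving ligand | remark | time |
|---|---|---|---|---|---|
| east | 0.50 M | 0.16 M | 0.25 M | run made earlier |  |
| south | 0.50 M | 0.45 M | 0.25 M | run made earlier |  |
| larch | 0.50 M | 0.500 M | 0.250 M |  | 2.5 d |
| ash | 0.50 M | 0.250 M | 0.250 M |  | 2.5 d |

| run | time / h | complex with one exchanged / % | starting complex / % |
|---|---|---|---|
| east | 8.00 | 6.2 | 81.1 |
| east | 15.0 | 9.4 | 71.5 |
| east | 20.0 | 9.8 | 66.7 |
| east | 30.0 | 12.3 | 57.3 |
| east | 40.0 | 14.2 | 49.8 |
| south | 3.00 | 7.9 | 83.7 |
| south | 8.00 | 15.4 | 70.4 |
| south | 15.0 | 20.1 | 57.0 |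
| south | 25.0 | 23.5 | 43.4 |
| south | 30.0 | 24.4 | 38.6 |
| south | 40.0 | 25.3 | 30.8 |

(each reading ± 0.3 percentage points)

- the earlier runs were read with a standard deviation of 0.3 percentage points
- a reading or a percentage of leaving ligand counts all its forms, free or not

1. which of these holds the largest part of the starting complex at the end of larch (starting complex / complex with three exchanged / complex with two exchanged / complex with one exchanged)
2. which of these holds the largest part of the starting complex at the end of ash (starting complex / complex with three exchanged / complex with two exchanged / complex with one exchanged)
3. how much complex with one exchanged is there at the end of ash, in percent of the starting complex charged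

Keep the ledger in incoming ligand, the limiting reagent, counted in percent of the starting complex charged. Credit east with its charge, 32.0%. Debit one ligand per complex with one exchanged: 14.2% at 40.0 h. Debit at least two per complex exchanged further, so the remainder covers at most 8.90% of the complex. Now close the books: 36.0% is neither starting complex nor complex with one exchanged, more than that cover, so on these readings at least 27.1% sits in some form that took no incoming ligand.

Carry this to ash. Interpolate on the ligand charge between east and south at 40.0 h: complex with one exchanged comes to 17.6%. Take that estimate for the end of ash as well. Shrink the interpolated starting complex as east's shrank from 20.0 h to 40.0 h, and it ends near 32.8%. The ligand ceiling of ash, half the charged ligand that complex with one exchanged leaves over, is 16.2%, less than that complex holds. So I expect starting complex to lead the four complexes in ash. For larch, south's last reading of complex with one exchanged gives a ceiling of 37.4%, above that reading, so I leave larch open.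

The forecast names complex with two exchanged for larch and complex with two exchanged for ash, with 20% (16% to 24%) of complex with one exchanged in ash, and says “ligand supply evidently does not cap conversion”.

Among the four complexes, the flasks give complex with one exchanged in larch, at 24.9%, and starting complex in ash, at 31.3%, and ash holds 20.4% of complex with one exchanged.

    complex with two exchanged + incoming ligand → leaving ligand + complex with three exchanged (k = 0.00140 M⁻¹ min⁻¹)
    starting complex + incoming ligand → leaving ligand + complex with one exchanged (k = 0.00170 M⁻¹ min⁻¹)
    leaving ligand + starting complex → side product (k = 0.00250 M⁻¹ min⁻¹)
    incoming ligand ⇌ dormant form (K = 0.970, k = 0.00460 min⁻¹)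
    complex with one exchanged + incoming ligand → leaving ligand + complex with two exchanged (k = 0.00190 M⁻¹ min⁻¹)
    crystals ⇌ leaving ligand, rate k6*(cs6 - [leaving ligand]) while solid is left; crystals form when [leaving ligand] > cs6 (solubility = 0.0750 M, k = 0.00680 min⁻¹)

Complexes exchanged beyond one hold 6.55% in ash, under the ceiling of 16.2%; side product, at 41.8%, is a form that took no incoming ligand. A neighbouring flask, ash with 0.10 M of incoming ligand, has 11.0% of complex with one exchanged, so its ceiling is 4.50%, and complex with two exchanged stands at 1.21% there. Ash is not at rest at 2.5 d: by 25.0 d starting complex falls to 0.0507%, side product rises to 68.2%, complex with two exchanged reaches 11.2%, and complex with one exchanged slips to 17.1%.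

(The data stem from a simulated flask from invented constants; scatter was added.)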